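# Proposed synthesis of CNP0287121.3 by an ester-tethered desymmetrizing Heck cyclization

## The problem

The target joins two 7-methoxycoumarins through a 3,6-dimethylcyclohex-2-ene: coumarin A (ring atoms primed) is bonded through C6′ to C1, a methine that is both allylic and benzylic, and coumarin B (ring atoms doubly primed) is bonded through C8″ and an (E)-ethenyl bridge to the quaternary carbon C6. C1 and C6 are the only stereocentres; they are adjacent, both R, and the aryl group on C1 is cis to the styryl arm on C6. Nothing else in the molecule can relay chirality, so the absolute configuration must come from a catalyst or from the chiral pool, and once one centre exists it must fix the other, which plain steric induction does poorly because the methyl group and the one-carbon arm on C6 are of similar size. The ring alkene has to end exactly at C2=C3, beside C1 and on the methyl-bearing carbon. Both coumarin lactones are opened or reduced by hydride and hard nucleophiles, the styryl and trisubstituted alkenes exclude unselective hydrogenation and strong acid, and the doubly activated C1–H invites alkene migration. The structural opening is that the oxygen on C7′ is ortho to the C6′–C1 bond and the one-carbon arm on C6 is cis to coumarin A. An ester from this oxygen to a carboxyl carbon on C6 therefore closes a six-membered ring (O, C=O, C6, C1, C6′, C7′), and if C6 lies on the mirror plane of a cyclohexa-2,5-diene, forming the C6′–C1 bond through this tether creates both stereocentres at once.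

## Retrosynthesis

**Coumarin A is made last.** In target 21 the C3′=C4′ bond and the O1′–C2′ bond of the pyranone of coumarin A are cut, giving salicylaldehyde 19. Removing the formyl group gives phenol 18, which is stored as silyl ether 17. The tether must later be cleaved with LiAlH4, which no coumarin survives, so ring A travels as a protected resorcinol. The forward steps must formylate ortho to the hydroxyl at C4a′ only; the para position is occupied by C1 and C8′ lies between two oxygens. They must also lactonize without harming coumarin B.

**Styryl double bond.** Cutting the C=C bond of the bridge between C6 and C8″ in 17 gives aldehyde 11 and phosphonate 16. Cutting the C6–vinyl bond instead would mean building the quaternary centre late, and cutting the vinyl–C8″ bond needs a vinyl group on C6 first. The chosen cut uses the tether carbon itself as the aldehyde, so no carbon is wasted, and coumarin B arrives complete. The forward reaction must be E-selective on a neopentyl aldehyde that cannot enolize.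

**Coumarin B fragment.** Phosphonate 16 is traced through bromide 15 and methyl ether 14 to hydroxycoumarin 13, whose pyranone is cut back to 2-methylresorcinol 12. The methyl group of 12 becomes the benzylic carbon on C8″.

**Undoing the tether.** Aldehyde 11 comes from alcohol 10, which comes from diol 9 by O-methylation. Diol 9 is the reduction product of lactone 8, in which the carboxyl carbon on C6 and the oxygen on C7′ are joined. These are functional-group changes only; both stereocentres are already present in 8.

**The extra alkene.** Lactone 8 is derived from diene lactone 7 by saturating C4=C5. This alkene is the price of a symmetric precursor. The forward step must reduce a cis-disubstituted alkene while the trisubstituted C2=C3 alkene of the same diene survives.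

**Key cut, C1–C6′.** Breaking this bond in 7 and restoring a bromine on C6′ and a hydrogen on C3 gives ester 6, an achiral aryl ester of a cyclohexa-2,5-diene acid. An intermolecular aryl addition to C1 would have no control over C1 relative to C6. The tether makes the cis relationship unavoidable and leaves only the choice between two enantiotopic alkenes to a chiral ligand. The precursor loses both stereocentres and a ring.

**Ester and its parts.** Ester 6 is cut at the acyl–oxygen bond into acid 3 and phenol 5. Acid 3 is the Birch reductive methylation product of 4-methylbenzoic acid 1, formed through enediolate 2. Phenol 5 is the mono-silyl ether of 4-bromoresorcinol 4. Only the cis-dimethyl isomer of the acid places a hydrogen on the carboxyl face at C4, so it must be separated from the diastereomer that forms beside it.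

## Roads not taken

Alternative 1: The cut is the C1–C6 ring bond, made together with the alkyl C–O bond of a six-membered lactone whose α-carbon is C6 and whose carbinol carbon is C3, carrying the (E)-arylvinyl group. Forward, the silyl ketene acetal of that lactone undergoes an Ireland–Claisen rearrangement through a boat-shaped transition state and gives cyclohexene acid A1.
- Merits: the absolute configuration is bought from a terpene alcohol of the chiral pool, so there is no enantioselectivity to win. The sigmatropic shift places C2=C3 directly, so no surplus alkene has to be removed and no diastereomer separated. In these three respects it is better than the chosen plan.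
- Weak points: the lactone needs chain degradation of the terpene, α-methylation, and arylation of its vinyl group with an ortho-oxygenated aryl halide. Ketene acetal formation with LiN(i-Pr)2 is not compatible with a coumarin, so ring A would again have to be masked. Chirality transfer depends on one boat conformer being preferred while a bond forms to a benzylic carbon next to a nascent quaternary centre. A1 still needs two steps to reach the aldehyde level.
- Against its advantages, the chosen plan reaches its key precursor in three steps from bulk aromatics and enforces the cis C1/C6 relationship by tether geometry, not by a conformational preference.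

Alternative 2: The cuts are C5–C6 and C1=C2. An α-cyano aldehyde adds to a vinyl ketone under a chiral primary amine–thiourea, and aldol condensation closes the ring to cyano enone A2.
- Merits: the quaternary centre is made enantioselectively from two small achiral pieces without metal or sacrificial stereocentre. The ketone allows the C3 methyl and the C2=C3 alkene to be installed by trapping the enolate formed on aryl conjugate addition, and the nitrile is the latent styryl carbon. Ring construction is more economical than in the chosen plan.
- Weak points: C1 is made in a separate step by conjugate addition of an ortho-alkoxy aryl metal to a β-carbon beside the quaternary centre. Its configuration rests only on the size difference between methyl and cyano; this should favour the needed isomer but does not guarantee it.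
- The chosen plan sets against this that both centres arise in one bond-forming event whose relative outcome is fixed by ring geometry.

Alternative 3: Ring A is cut apart so that it is built onto C1. A diazo enone is irradiated, the vinylketene from Wolff rearrangement adds a silyloxyalkyne, and ring opening followed by electrocyclization gives phenol A3.
- Merits: the two ring A oxygens emerge differentiated (free hydroxyl on C7′, silylated oxygen on C8a′) without any selective protection, which is cleaner than the selective silylation used here. A3 is simply the tert-butyldimethylsilyl ether of intermediate 9, so the endgame would be the same.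
- Weak points: the benzannulation creates no stereocentre. C1 and C6 must already be present in the diazo ketone, so the stereochemical problem is moved, not solved. Diazo transfer and a photochemical step are added, and an aromatic ring is assembled that can be bought.
- The chosen plan uses a commercial arene for ring A and spends its key step on the two stereocentres.

Key step: step 4

Assumptions: the cis and trans acids from step 1 are taken to be separable and assignable before use, and the BINAP enantiomer that selects the alkene leading to (6aS,10aS)-7 is chosen by trial.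

## Route

Step 1
Reactants: 1 4-methylbenzoic acid
Product: 3 cis-1,4-dimethylcyclohexa-2,5-diene-1-carboxylic acid, via dilithium enediolate 2 (not isolated)
Conditions: Li, NH3(l)/THF, −78 °C; MeI, −78 °C; NH4Cl, then aq. HCl; cis acid separated from the trans isomer by fractional crystallisation of the dicyclohexylammonium salts
Reagents that add atoms: iodomethane, CI
Why: Birch reduction gives enediolate 2, which is C-methylated at the carboxyl-bearing carbon (Birch reductive alkylation); the remote 4-methyl group gives no useful facial bias and the electrophile tends to enter anti to it, so both diastereomers are expected and only the achiral cis-dimethyl acid 3, which has the C4 hydrogen on the carboxyl face, is carried on.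

Step 2
Reactants: 4 4-bromoresorcinol
Product: 5 2-bromo-5-[(triisopropylsilyl)oxy]phenol
Conditions: i-Pr3SiCl (1.0 equiv), imidazole, CH2Cl2, 0 °C
Reagents that add atoms: chlorotriisopropylsilane, CC(C)[Si](Cl)(C(C)C)C(C)C
Why: Silylation of a phenol; the hydroxyl para to bromine is unhindered whereas the one ortho to bromine is shielded, so the bulky chlorosilane should select the former and leave the ortho hydroxyl for the tether.

Step 3
Reactants: 3 cis-1,4-dimethylcyclohexa-2,5-diene-1-carboxylic acid; 5 2-bromo-5-[(triisopropylsilyl)oxy]phenol
Product: 6 2-bromo-5-[(triisopropylsilyl)oxy]phenyl cis-1,4-dimethylcyclohexa-2,5-diene-1-carboxylate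
Conditions: N,N'-dicyclohexylcarbodiimide, 4-(dimethylamino)pyridine (cat.), CH2Cl2, 0 °C to rt
Reagents that add atoms: none
Why: Steglich esterification; acyl transfer through the acylpyridinium overcomes the hindrance of the α-quaternary acid, and the neutral conditions touch neither the skipped diene nor the aryl bromide.

Step 4
Reactants: 6 2-bromo-5-[(triisopropylsilyl)oxy]phenyl cis-1,4-dimethylcyclohexa-2,5-diene-1-carboxylate
Product: 7 (6aS,10aS)-6a,9-dimethyl-3-[(triisopropylsilyl)oxy]-6a,10a-dihydro-6H-benzo[c]chromen-6-one
Conditions: Pd2(dba)3 (5 mol %), 2,2'-bis(diphenylphosphino)-1,1'-binaphthyl [BINAP, 12 mol %, used as whichever enantiomer delivers (6aS,10aS)-7], Ag3PO4 (2 equiv), NMP, 80 °C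
Reagents that add atoms: none
Why: Zerovalent palladium carrying BINAP inserts into the C–Br bond, Ag3PO4 removes bromide to give a cationic arylpalladium that keeps both phosphorus atoms bound, and the aryl group adds syn to one of the two enantiotopic ring alkenes before syn β-hydride elimination (asymmetric intramolecular Mizoroki–Heck reaction). The closest known reaction type is the BINAP-controlled Heck desymmetrization of 1,1-disubstituted cyclohexa-2,5-dienes, combined with aryl-ester-tethered arylpalladium cyclizations to six-membered lactones. The lactone closes in the 6-exo-trig mode, the aryl carbon attacking the alkene carbon next to the quaternary carbon. The quaternary carbon C6a (C6 of the target) becomes stereogenic only through the choice between the two alkenes, which the chiral ligand makes; C10a (C1 of the target) is set in the same insertion, and the three-atom ester tether can deliver the aryl group only to the face that carries the carboxyl carbon, so the ring fusion is cis. After insertion palladium sits on the ester face, where the only syn β-hydrogen is the one on the methyl-bearing carbon (the reason the cis acid is required), so elimination can give only the C9=C10 alkene (C2=C3 of the target); the hydrogen on C10a is anti and cannot be lost. The step needs enantiotopic-group selectivity, secured by the rigid chelating ligand on cationic palladium, and regioselective elimination, secured by the substrate; the silver salt also suppresses re-addition of palladium hydride and alkene migration.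

Step 5
Reactants: 7 (6aS,10aS)-6a,9-dimethyl-3-[(triisopropylsilyl)oxy]-6a,10a-dihydro-6H-benzo[c]chromen-6-one
Product: 8 (6aS,10aS)-6a,9-dimethyl-3-[(triisopropylsilyl)oxy]-6a,7,8,10a-tetrahydro-6H-benzo[c]chromen-6-one
Conditions: 2-nitrobenzenesulfonohydrazide, Et3N, CH2Cl2, rt (diimide formed in the flask; reagent added in portions until 7 is consumed)
Reagents that add atoms: none
Why: Diimide reduction; the concerted hydrogen transfer is much faster to the cis-disubstituted C7=C8 alkene than to the trisubstituted C9=C10 alkene, and once the diene is broken the remaining alkene is isolated and slower still; no stereocentre is touched.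

Step 6
Reactants: 8 (6aS,10aS)-6a,9-dimethyl-3-[(triisopropylsilyl)oxy]-6a,7,8,10a-tetrahydro-6H-benzo[c]chromen-6-one
Product: 9 2-[(1R,6S)-6-(hydroxymethyl)-3,6-dimethylcyclohex-2-en-1-yl]-5-[(triisopropylsilyl)oxy]phenol
Conditions: LiAlH4, THF, 0 °C; aq. potassium sodium tartrate
Reagents that add atoms: none
Why: Hydride reduction of the aryl lactone releases the phenol on C7′ and turns the tether carbon into a primary alcohol; C6 is quaternary and C1 is not α to the carbonyl, so neither centre can epimerize, and the aryl silyl ether and the alkene are inert.

Step 7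
Reactants: 9 2-[(1R,6S)-6-(hydroxymethyl)-3,6-dimethylcyclohex-2-en-1-yl]-5-[(triisopropylsilyl)oxy]phenol
Product: 10 [(1S,2R)-2-{2-methoxy-4-[(triisopropylsilyl)oxy]phenyl}-1,4-dimethylcyclohex-3-en-1-yl]methanol
Conditions: MeI, K2CO3, acetone, rt
Reagents that add atoms: iodomethane, CI
Why: Williamson ether synthesis; carbonate deprotonates only the phenol, so the oxygen on C7′ is methylated and the neopentyl alcohol is left free, while the hindered silyl ether withstands carbonate in an aprotic solvent.

Step 8
Reactants: 10 [(1S,2R)-2-{2-methoxy-4-[(triisopropylsilyl)oxy]phenyl}-1,4-dimethylcyclohex-3-en-1-yl]methanol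
Product: 11 (1S,2S)-2-{2-methoxy-4-[(triisopropylsilyl)oxy]phenyl}-1,4-dimethylcyclohex-3-ene-1-carbaldehyde
Conditions: Dess–Martin periodinane, NaHCO3, CH2Cl2, rt
Reagents that add atoms: none
Why: Dess–Martin oxidation of a primary alcohol; the aldehyde has no α-hydrogen, so it can neither epimerize nor over-oxidize under these buffered conditions (the change of descriptor at C2 is a priority change only).

Step 9
Reactants: 12 2-methylresorcinol
Product: 13 7-hydroxy-8-methyl-2H-chromen-2-one
Conditions: malic acid, conc. H2SO4, 100 °C
Reagents that add atoms: malic acid, OC(CC(=O)O)C(=O)O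
Why: Pechmann condensation; malic acid loses carbon monoxide and water to give formylacetic acid, which attacks the position ortho to one hydroxyl and para to the other and lactonizes, so the methyl group ends at C8.

Step 10
Reactants: 13 7-hydroxy-8-methyl-2H-chromen-2-one
Product: 14 7-methoxy-8-methyl-2H-chromen-2-one
Conditions: MeI, K2CO3, acetone, reflux
Reagents that add atoms: iodomethane, CI
Why: Williamson ether synthesis on the only acidic hydroxyl.

Step 11
Reactants: 14 7-methoxy-8-methyl-2H-chromen-2-one
Product: 15 8-(bromomethyl)-7-methoxy-2H-chromen-2-one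
Conditions: N-bromosuccinimide, azobis(isobutyronitrile) (cat.), PhCF3, reflux
Reagents that add atoms: N-bromosuccinimide, O=C1CCC(=O)N1Br
Why: Wohl–Ziegler bromination; under radical conditions in a non-polar solvent the benzylic methyl group reacts in preference to the ring or the pyranone alkene.

Step 12
Reactants: 15 8-(bromomethyl)-7-methoxy-2H-chromen-2-one
Product: 16 diethyl [(7-methoxy-2-oxo-2H-chromen-8-yl)methyl]phosphonate
Conditions: P(OEt)3, neat, 130 °C
Reagents that add atoms: triethyl phosphite, CCOP(OCC)OCC
Why: Michaelis–Arbuzov reaction of a reactive benzylic bromide; bromoethane distils off and the lactone is inert to the phosphite.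

Step 13
Reactants: 11 (1S,2S)-2-{2-methoxy-4-[(triisopropylsilyl)oxy]phenyl}-1,4-dimethylcyclohex-3-ene-1-carbaldehyde; 16 diethyl [(7-methoxy-2-oxo-2H-chromen-8-yl)methyl]phosphonate
Product: 17 8-{(E)-2-[(1R,2R)-2-{2-methoxy-4-[(triisopropylsilyl)oxy]phenyl}-1,4-dimethylcyclohex-3-en-1-yl]ethenyl}-7-methoxy-2H-chromen-2-one
Conditions: NaH added to 11 and 16 in THF, 0 °C to rt
Reagents that add atoms: none
Why: Horner–Wadsworth–Emmons olefination; the aldehyde has no α-hydrogen, so base can be added to a mixture of both partners, which keeps the phosphonate anion dilute and spares the lactone of 16, and the stabilized benzylic phosphonate should give the E alkene.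

Step 14
Reactants: 17 8-{(E)-2-[(1R,2R)-2-{2-methoxy-4-[(triisopropylsilyl)oxy]phenyl}-1,4-dimethylcyclohex-3-en-1-yl]ethenyl}-7-methoxy-2H-chromen-2-one
Product: 18 8-{(E)-2-[(1R,2R)-2-(4-hydroxy-2-methoxyphenyl)-1,4-dimethylcyclohex-3-en-1-yl]ethenyl}-7-methoxy-2H-chromen-2-one
Conditions: Bu4NF, AcOH, THF, 0 °C
Reagents that add atoms: none
Why: Fluoride cleaves the aryl silyl ether; acetic acid buffers the phenoxide so that the coumarin lactone is not opened, and no acid strong enough to move the ring alkene is present.

Step 15
Reactants: 18 8-{(E)-2-[(1R,2R)-2-(4-hydroxy-2-methoxyphenyl)-1,4-dimethylcyclohex-3-en-1-yl]ethenyl}-7-methoxy-2H-chromen-2-one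
Product: 19 2-hydroxy-4-methoxy-5-[(1R,6R)-6-[(E)-2-(7-methoxy-2-oxo-2H-chromen-8-yl)ethenyl]-3,6-dimethylcyclohex-2-en-1-yl]benzaldehyde
Conditions: MgCl2, Et3N, (CH2O)n, MeCN, reflux
Reagents that add atoms: formaldehyde (as paraformaldehyde), C=O
Why: ortho-Formylation of a magnesium phenoxide with formaldehyde (Casnati–Skattebøl reaction); the para position is occupied by C1, and of the two ortho positions C4a′ is open and para to the methoxy group while C8′ lies between two oxygens, so the aldehyde should enter at C4a′.

Step 16
Reactants: 19 2-hydroxy-4-methoxy-5-[(1R,6R)-6-[(E)-2-(7-methoxy-2-oxo-2H-chromen-8-yl)ethenyl]-3,6-dimethylcyclohex-2-en-1-yl]benzaldehyde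
Product: 21 7-methoxy-6-[(1R,6R)-6-[(E)-2-(7-methoxy-2-oxo-2H-chromen-8-yl)ethenyl]-3,6-dimethylcyclohex-2-en-1-yl]-2H-chromen-2-one (target), via ethyl hydroxycinnamate 20 (not isolated)
Conditions: Ph3P=CHCO2Et, PhNEt2, reflux
Reagents that add atoms: ethyl (triphenylphosphoranylidene)acetate, CCOC(=O)C=P(c1ccccc1)(c1ccccc1)c1ccccc1
Why: Wittig olefination of the salicylaldehyde gives cinnamate 20, which at this temperature isomerizes to the Z form and lactonizes with loss of ethanol (Wittig lactonization to a coumarin); no stereocentre is involved.

## Compound list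

1 | 4-methylbenzoic acid | Cc1ccc(C(=O)O)cc1 | starting material
2 | dilithium (4-methylcyclohexa-2,5-dien-1-ylidene)methanediolate | [Li+].[Li+].CC1C=CC(=C([O-])[O-])C=C1 | intermediate (not isolated)
3 | cis-1,4-dimethylcyclohexa-2,5-diene-1-carboxylic acid | C[C@@H]1C=C[C@@](C)(C(=O)O)C=C1 | intermediate
4 | 4-bromoresorcinol (4-bromobenzene-1,3-diol) | Oc1ccc(Br)c(O)c1 | starting material
5 | 2-bromo-5-[(triisopropylsilyl)oxy]phenol | CC(C)[Si](Oc1ccc(Br)c(O)c1)(C(C)C)C(C)C | intermediate
6 | 2-bromo-5-[(triisopropylsilyl)oxy]phenyl cis-1,4-dimethylcyclohexa-2,5-diene-1-carboxylate | C[C@@H]1C=C[C@@](C)(C(=O)Oc2cc(O[Si](C(C)C)(C(C)C)C(C)C)ccc2Br)C=C1 | intermediate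
7 | (6aS,10aS)-6a,9-dimethyl-3-[(triisopropylsilyl)oxy]-6a,10a-dihydro-6H-benzo[c]chromen-6-one | O=C1Oc2cc(O[Si](C(C)C)(C(C)C)C(C)C)ccc2[C@@H]2C=C(C)C=C[C@]12C | intermediate
8 | (6aS,10aS)-6a,9-dimethyl-3-[(triisopropylsilyl)oxy]-6a,7,8,10a-tetrahydro-6H-benzo[c]chromen-6-one | O=C1Oc2cc(O[Si](C(C)C)(C(C)C)C(C)C)ccc2[C@@H]2C=C(C)CC[C@]12C | intermediate
9 | 2-[(1R,6S)-6-(hydroxymethyl)-3,6-dimethylcyclohex-2-en-1-yl]-5-[(triisopropylsilyl)oxy]phenol | Oc1cc(O[Si](C(C)C)(C(C)C)C(C)C)ccc1[C@@H]1C=C(C)CC[C@@]1(CO)C | intermediate
10 | [(1S,2R)-2-{2-methoxy-4-[(triisopropylsilyl)oxy]phenyl}-1,4-dimethylcyclohex-3-en-1-yl]methanol | COc1cc(O[Si](C(C)C)(C(C)C)C(C)C)ccc1[C@@H]1C=C(C)CC[C@@]1(CO)C | intermediate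
11 | (1S,2S)-2-{2-methoxy-4-[(triisopropylsilyl)oxy]phenyl}-1,4-dimethylcyclohex-3-ene-1-carbaldehyde | COc1cc(O[Si](C(C)C)(C(C)C)C(C)C)ccc1[C@@H]1C=C(C)CC[C@@]1(C=O)C | intermediate
12 | 2-methylresorcinol (2-methylbenzene-1,3-diol) | Cc1c(O)cccc1O | starting material
13 | 7-hydroxy-8-methyl-2H-chromen-2-one | Cc1c(O)ccc2ccc(=O)oc12 | intermediate
14 | 7-methoxy-8-methyl-2H-chromen-2-one | COc1ccc2ccc(=O)oc2c1C | intermediate
15 | 8-(bromomethyl)-7-methoxy-2H-chromen-2-one | COc1ccc2ccc(=O)oc2c1CBr | intermediate
16 | diethyl [(7-methoxy-2-oxo-2H-chromen-8-yl)methyl]phosphonate | CCOP(=O)(OCC)Cc1c(OC)ccc2ccc(=O)oc12 | intermediate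
17 | 8-{(E)-2-[(1R,2R)-2-{2-methoxy-4-[(triisopropylsilyl)oxy]phenyl}-1,4-dimethylcyclohex-3-en-1-yl]ethenyl}-7-methoxy-2H-chromen-2-one | COc1cc(O[Si](C(C)C)(C(C)C)C(C)C)ccc1[C@@H]1C=C(C)CC[C@]1(C)/C=C/c1c(OC)ccc2ccc(=O)oc12 | intermediate
18 | 8-{(E)-2-[(1R,2R)-2-(4-hydroxy-2-methoxyphenyl)-1,4-dimethylcyclohex-3-en-1-yl]ethenyl}-7-methoxy-2H-chromen-2-one | COc1cc(O)ccc1[C@@H]1C=C(C)CC[C@]1(C)/C=C/c1c(OC)ccc2ccc(=O)oc12 | intermediate
19 | 2-hydroxy-4-methoxy-5-[(1R,6R)-6-[(E)-2-(7-methoxy-2-oxo-2H-chromen-8-yl)ethenyl]-3,6-dimethylcyclohex-2-en-1-yl]benzaldehyde | COc1cc(O)c(C=O)cc1[C@@H]1C=C(C)CC[C@]1(C)/C=C/c1c(OC)ccc2ccc(=O)oc12 | intermediate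
20 | ethyl (E)-3-{2-hydroxy-4-methoxy-5-[(1R,6R)-6-[(E)-2-(7-methoxy-2-oxo-2H-chromen-8-yl)ethenyl]-3,6-dimethylcyclohex-2-en-1-yl]phenyl}prop-2-enoate | CCOC(=O)/C=C/c1cc([C@@H]2C=C(C)CC[C@]2(C)/C=C/c2c(OC)ccc3ccc(=O)oc23)c(OC)cc1O | intermediate (not isolated)
21 | 7-methoxy-6-[(1R,6R)-6-[(E)-2-(7-methoxy-2-oxo-2H-chromen-8-yl)ethenyl]-3,6-dimethylcyclohex-2-en-1-yl]-2H-chromen-2-one | COc1cc2oc(=O)ccc2cc1[C@@H]1C=C(C)CC[C@]1(C)/C=C/c1c(OC)ccc2ccc(=O)oc12 | target

## Step count and risks

Total: 16 steps. Longest linear sequence: 11 steps (1, 3, 4, 5, 6, 7, 8, 13, 14, 15, 16) from 4-methylbenzoic acid.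

**Step 4 (key step).** The most likely failure is incomplete differentiation of the two enantiotopic alkenes. The ester tether must first rotate into its less favoured s-cis form, and the insertion transition state is looser than with all-carbon tethers. The electron-rich aryl bromide also adds slowly to zerovalent palladium, which gives hydrodebromination and ester cleavage time to compete. The fallback replaces catalyst control of enantiopurity by resolution; it sets out from alcohol 10 and returns to 10. Alcohol 10 of whatever enantiomeric purity is acylated with (2R)-2-methoxy-2-phenylacetyl chloride and pyridine. The diastereomeric esters are separated by chromatography or crystallization, and the one kept is [(1S,2R)-2-{2-methoxy-4-[(triisopropylsilyl)oxy]phenyl}-1,4-dimethylcyclohex-3-en-1-yl]methyl (2R)-2-methoxy-2-phenylacetate F1. LiAlH4 in THF at 0 °C then releases pure 10 without touching the silyl ether. The same detour resolves racemic material if the cyclization is run with PPh3.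

**Step 1.** The most likely failure is an unfavourable diastereomer distribution, because methyl iodide enters preferentially anti to the 4-methyl group and the needed cis acid is then the minor product. The two acids are also nearly identical and may separate poorly. The fallback removes the sacrificial stereocentre; it sets out from phenol 5 and returns at 7. Benzoic acid is reduced and methylated as in step 1 to 1-methylcyclohexa-2,5-diene-1-carboxylic acid F2, which has no diastereomer. Esterification with 5 as in step 3 gives 2-bromo-5-[(triisopropylsilyl)oxy]phenyl 1-methylcyclohexa-2,5-diene-1-carboxylate F3. Oxidation of the doubly allylic CH2 group with CrO3 and 3,5-dimethylpyrazole gives the cross-conjugated dienone 2-bromo-5-[(triisopropylsilyl)oxy]phenyl 1-methyl-4-oxocyclohexa-2,5-diene-1-carboxylate F4. A desymmetrizing reductive Heck cyclization (Pd(OAc)2, BINAP of the handedness that delivers the (6aS,10aS) product, HCO2Na, DMF, 80 °C) adds the aryl group to one enantiotopic enone β-carbon through the same tether and gives (6aS,10aS)-6a-methyl-3-[(triisopropylsilyl)oxy]-10,10a-dihydro-6H-benzo[c]chromene-6,9(6aH)-dione F5. The ketone of F5 can enolize only toward C10, so LiN(SiMe3)2 and PhNTf2 at −78 °C give (6aS,10aS)-6a-methyl-6-oxo-3-[(triisopropylsilyl)oxy]-6a,10a-dihydro-6H-benzo[c]chromen-9-yl trifluoromethanesulfonate F6. Stille coupling with Me4Sn (Pd(PPh3)4, LiCl, THF, reflux) gives 7. The detour costs three more steps but needs neither a syn β-hydrogen nor a diastereomer separation.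

**Step 5.** The most likely failure is over-reduction of the trisubstituted alkene, or incomplete conversion if the reagent is withheld, since the selectivity rests only on a rate difference between two alkenes of one diene. The fallback uses a directing group; it sets out from 7 and returns at 9. LiAlH4 opens the lactone of 7 first and gives 2-[(1R,6S)-6-(hydroxymethyl)-3,6-dimethylcyclohexa-2,4-dien-1-yl]-5-[(triisopropylsilyl)oxy]phenol F7. Hydrogenation with [Rh(nbd)(dppb)]BF4 and H2 in CH2Cl2 is then directed by the primary hydroxyl on C6 to the homoallylic C4=C5 alkene, which the catalyst reaches far more easily than the trisubstituted, more remote C2=C3 alkene, and gives 9.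

**Step 13.** The most likely failure is slow addition of the ortho,ortho'-disubstituted benzylic phosphonate anion to the neopentyl aldehyde, which leaves the anion time to attack the lactone of another molecule of 16. The fallback avoids carbanions; it sets out from 11 and returns at 17. Methylenation of 11 with Ph3P=CH2 gives triisopropyl{3-methoxy-4-[(1R,6R)-6-ethenyl-3,6-dimethylcyclohex-2-en-1-yl]phenoxy}silane F8. Commercial 7-hydroxycoumarin is iodinated with I2 and KI in aqueous NH3 to 7-hydroxy-8-iodo-2H-chromen-2-one F9 and methylated (MeI, K2CO3) to 8-iodo-7-methoxy-2H-chromen-2-one F10. A Mizoroki–Heck reaction of F8 with F10 (Pd(OAc)2, Bu4NCl, NaHCO3, DMF, 80 °C) gives 17. The vinyl group sits on a quaternary carbon, so β-hydride elimination can occur only toward the aryl-bearing carbon and gives the E styryl alkene, and the trisubstituted ring alkene is too hindered to compete.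

## Further compounds

F1 | step 4 | [(1S,2R)-2-{2-methoxy-4-[(triisopropylsilyl)oxy]phenyl}-1,4-dimethylcyclohex-3-en-1-yl]methyl (2R)-2-methoxy-2-phenylacetate | COc1cc(O[Si](C(C)C)(C(C)C)C(C)C)ccc1[C@@H]1C=C(C)CC[C@@]1(COC(=O)[C@H](OC)c1ccccc1)C
F2 | step 1 | 1-methylcyclohexa-2,5-diene-1-carboxylic acid | CC1(C(=O)O)C=CCC=C1
F3 | step 1 | 2-bromo-5-[(triisopropylsilyl)oxy]phenyl 1-methylcyclohexa-2,5-diene-1-carboxylate | CC1(C(=O)Oc2cc(O[Si](C(C)C)(C(C)C)C(C)C)ccc2Br)C=CCC=C1
F4 | step 1 | 2-bromo-5-[(triisopropylsilyl)oxy]phenyl 1-methyl-4-oxocyclohexa-2,5-diene-1-carboxylate | CC1(C(=O)Oc2cc(O[Si](C(C)C)(C(C)C)C(C)C)ccc2Br)C=CC(=O)C=C1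
F5 | step 1 | (6aS,10aS)-6a-methyl-3-[(triisopropylsilyl)oxy]-10,10a-dihydro-6H-benzo[c]chromene-6,9(6aH)-dione | O=C1Oc2cc(O[Si](C(C)C)(C(C)C)C(C)C)ccc2[C@@H]2CC(=O)C=C[C@]12C
F6 | step 1 | (6aS,10aS)-6a-methyl-6-oxo-3-[(triisopropylsilyl)oxy]-6a,10a-dihydro-6H-benzo[c]chromen-9-yl trifluoromethanesulfonate | O=C1Oc2cc(O[Si](C(C)C)(C(C)C)C(C)C)ccc2[C@@H]2C=C(OS(=O)(=O)C(F)(F)F)C=C[C@]12C
F7 | step 5 | 2-[(1R,6S)-6-(hydroxymethyl)-3,6-dimethylcyclohexa-2,4-dien-1-yl]-5-[(triisopropylsilyl)oxy]phenol | Oc1cc(O[Si](C(C)C)(C(C)C)C(C)C)ccc1[C@@H]1C=C(C)C=C[C@@]1(CO)C
F8 | step 13 | triisopropyl{3-methoxy-4-[(1R,6R)-6-ethenyl-3,6-dimethylcyclohex-2-en-1-yl]phenoxy}silane | COc1cc(O[Si](C(C)C)(C(C)C)C(C)C)ccc1[C@@H]1C=C(C)CC[C@]1(C)C=C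
F9 | step 13 | 7-hydroxy-8-iodo-2H-chromen-2-one | Oc1ccc2ccc(=O)oc2c1I
F10 | step 13 | 8-iodo-7-methoxy-2H-chromen-2-one | COc1ccc2ccc(=O)oc2c1I
A1 | alternative 1 | (1S,2S)-2-(7-methoxy-2-oxo-2H-chromen-6-yl)-1,4-dimethylcyclohex-3-ene-1-carboxylic acid | COc1cc2oc(=O)ccc2cc1[C@@H]1C=C(C)CC[C@]1(C)C(=O)O
A2 | alternative 2 | (S)-1-methyl-4-oxocyclohex-2-ene-1-carbonitrile | O=C1CC[C@](C)(C#N)C=C1
A3 | alternative 3 | 2-[(1R,6S)-6-{[(tert-butyldimethylsilyl)oxy]methyl}-3,6-dimethylcyclohex-2-en-1-yl]-5-[(triisopropylsilyl)oxy]phenol | Oc1cc(O[Si](C(C)C)(C(C)C)C(C)C)ccc1[C@@H]1C=C(C)CC[C@]1(C)CO[Si](C)(C)C(C)(C)C
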